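**Plan**

1. Retrosynthesis: the C15 acetate and the C8 (Z)-2-(acetoxymethyl)but-2-enoate come off first. The tricycle is then cut at C7–C8 (oxepane ring C), at C7=C11 and O–C12 of lactone ring A, at C6–C7, at C5–O of oxepane ring B and at C3–C4. This leaves (R)-linalool (C1–C3, C8–C10, C14), vinyl ethylene carbonate (C4–C6, C15), vinylmagnesium bromide (C7) and 2-(bromomethyl)acrylic acid (C11–C13).
2. Forward order: the chain is joined by iridium-catalysed (hydroxymethyl)allylation; ring B closes by oxymercuration (C5–O); ring A is built as a 3-(bromomethyl)butenolide (vinyl addition, acylation, ring-closing metathesis); ring C closes last by intramolecular chromium-mediated allylation; acylation at O8, desilylation and acetylation at O15 finish the route.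
3. Enabling feature: with ring A held as the endocyclic butenolide, C13–C11=C7 is an allyl unit whose γ-carbon is C7, and the C8 carbonyl is tied to C6 through C9–C10–O–C5. The SE2′ union makes C7–C8, sets C7 and C8 and returns the exocyclic C11=C13 methylene.
4. Stereochemistry: C10 comes from (R)-linalool; C3 and C4 (anti) from the chiral iridium catalyst; C5 from a cis-fused silylene ring used as a temporary template; C6 from chelation-controlled vinyl addition; C7 and C8 from the closed transition state of the ring-C closure; the Z acyl group from a configurationally stable vinyllithium.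

Key step: step 13

Remark 1: locants C1–C15 follow the germacrane numbering of the target in every intermediate. Ring A is O–C6–C7–C11–C12 (C13 = methylene); ring B is O, C5, C4, C3, C2, C1, C10; ring C is O, C5, C6, C7, C8, C9, C10; C14 is the methyl on C10 and C15 the CH2 on C4.
Remark 2: in the given configuration the C6 arm on C5 and the C9 arm on C10 lie on opposite faces of ring B (C14 is cis to C6), so ring C closes as a strained, trans-bridged 11-oxabicyclo[4.4.1]undecane.
Remark 3 (assumption): the SEGPHOS enantiomer written in step 4 is taken to be the one that gives the (3R,4R) adduct; its antipode is used otherwise.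

**Route**

Step 1
Reactants: 1 (R)-(−)-linalool
Product: 2 (3R)-3,7-dimethyloct-6-ene-1,3-diol
Conditions: 9-borabicyclo[3.3.1]nonane (9-BBN), THF, 0 to 25 °C; then NaOH, H2O2
Reagents that add atoms: hydrogen peroxide, OO
Why: anti-Markovnikov hydroboration–oxidation; 9-BBN should add only to the monosubstituted vinyl group, the trisubstituted alkene being far slower, and C10 is not touched.

Step 2
Reactants: 2 (3R)-3,7-dimethyloct-6-ene-1,3-diol
Product: 3 (3R)-1-[(tert-butyldimethylsilyl)oxy]-3,7-dimethyloct-6-en-3-ol
Conditions: TBSCl, imidazole, CH2Cl2, 0 °C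
Reagents that add atoms: tert-butyldimethylsilyl chloride, CC(C)(C)[Si](C)(C)Cl
Why: silyl ether formation, which should be selective for the primary over the tertiary hydroxyl.

Step 3
Reactants: 3 (3R)-1-[(tert-butyldimethylsilyl)oxy]-3,7-dimethyloct-6-en-3-ol
Product: 4 (5R)-5-{2-[(tert-butyldimethylsilyl)oxy]ethyl}-5-methyloxolan-2-ol (lactol, both anomers)
Conditions: O3, CH2Cl2–MeOH, −78 °C; then Me2S
Reagents that add atoms: ozone, [O-][O+]=O
Why: ozonolysis of the only alkene gives the C3 aldehyde, which should close onto the tertiary hydroxyl as a five-membered lactol, a stable aldehyde equivalent.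

Step 4
Reactants: 4 lactol; 5 4-vinyl-1,3-dioxolan-2-one (vinyl ethylene carbonate)
Product: 6 (2R,3R,6R)-8-[(tert-butyldimethylsilyl)oxy]-2-ethenyl-6-methyloctane-1,3,6-triol
Conditions: [Ir(cod)Cl]2 (2.5 mol %), (S)-SEGPHOS (5 mol %), 4-cyano-3-nitrobenzoic acid (10 mol %), K3PO4 (5 mol %), i-PrOH (2 equiv), THF, 60 °C
Reagents that add atoms: none
Why: iridium-catalysed transfer-hydrogenative carbonyl (hydroxymethyl)allylation; decarboxylative ionisation of 5 gives a (hydroxymethyl)allyl–iridium species that should add to the aldehyde in equilibrium with 4 through a chair-like closed transition state of the (E)-σ-allyl, giving the anti C3/C4 pair, with the absolute sense fixed by the ligand because C10 is remote.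

Step 5
Reactants: 6 triol
Product: 7 (4R,5R)-2,2-di-tert-butyl-4-{(3R)-5-[(tert-butyldimethylsilyl)oxy]-3-hydroxy-3-methylpentyl}-5-ethenyl-1,3,2-dioxasilinane
Conditions: t-Bu2Si(OTf)2, 2,6-lutidine, CH2Cl2, 0 °C
Reagents that add atoms: di-tert-butylsilyl bis(trifluoromethanesulfonate), CC(C)(C)[Si](OS(=O)(=O)C(F)(F)F)(OS(=O)(=O)C(F)(F)F)C(C)(C)C
Why: silylene protection; the 1,3-diol (O3, O15) should form the six-membered silylene much faster than the tertiary hydroxyl reacts, and this temporary ring holds the C2 arm and the vinyl group cis for the closure of ring B (it is removed in step 19).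

Step 6
Reactants: 7 silylene-protected tertiary alcohol
Product: 9 ring-B alcohol (3R,4S,5R,10R): oxepane O–C5–C4–C3–C2–C1–C10 with CH2OH (C6) on C5, CH3 and CH2CH2OTBS on C10, O3 and O15 joined as di-tert-butylsilylene, via alkylmercury trifluoroacetate 8 (not isolated)
Conditions: Hg(OCOCF3)2, NaHCO3, CH2Cl2, 0 °C; then NaBH4, O2, DMF, 0 °C
Reagents that add atoms: dioxygen, O=O
Why: intramolecular oxymercuration (7-exo, Markovnikov attack of the tertiary hydroxyl at C5) followed by oxidative demercuration of C6–Hg to C6–OH; with the allylic C4–H eclipsing the alkene and the oxygen delivered from the C3 side, C6 should end on the convex face of the cis-fused silylene/oxepane bicycle, trans to C15.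

Step 7
Reactants: 9 ring-B alcohol
Product: 10 ring-B aldehyde (3R,4S,5R,10R), CHO (C6) on C5
Conditions: Dess–Martin periodinane, CH2Cl2, 25 °C
Reagents that add atoms: none
Why: Dess–Martin oxidation of the primary alcohol under non-basic conditions, which should not epimerise the α-alkoxy centre C5.

Step 8
Reactants: 10 ring-B aldehyde
Product: 11 allylic alcohol (3R,4S,5R,6R,10R), CH(OH)CH=CH2 on C5
Conditions: MgBr2·OEt2, CH2Cl2, −78 °C; then CH2=CHMgBr, THF, −78 °C
Reagents that add atoms: vinylmagnesium bromide, C=C[Mg]Br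
Why: Cram-chelate Grignard addition; magnesium bridges the aldehyde oxygen and the ring oxygen on C5, and attack anti to C4 should give the syn C5–O/C6–OH relation that ring A needs.

Step 9
Reactants: 11 allylic alcohol; 12 2-(bromomethyl)acrylic acid
Product: 13 O6 2-(bromomethyl)acrylate of 11 (3R,4S,5R,6R,10R)
Conditions: DCC, DMAP (5 mol %), CH2Cl2, −20 to 0 °C
Reagents that add atoms: none
Why: Steglich esterification of the secondary allylic alcohol with retention at C6; low temperature and a catalytic amount of DMAP should keep the allylic bromide intact.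

Step 10
Reactants: 13 diene ester
Product: 14 3-(bromomethyl)butenolide (3R,4S,5R,6R,10R): ring A as O–C6–C7=C11(CH2Br)–C12(=O) on C5 of ring B, C8 as CH2OTBS
Conditions: second-generation Grubbs catalyst RuCl2(=CHPh)(PCy3)(H2IMes) (10 mol %), CH2Cl2, 40 °C
Reagents that add atoms: none
Why: ring-closing metathesis between the C7 vinyl group and the 1,1-disubstituted acrylate alkene should close the five-membered butenolide with loss of ethene; the ruthenium carbene tolerates allylic bromides.

Step 11
Reactants: 14 butenolide TBS ether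
Product: 15 butenolide primary alcohol (3R,4S,5R,6R,10R), CH2CH2OH on C10
Conditions: PPTS (0.2 equiv), MeOH, 25 °C
Reagents that add atoms: none
Why: acid-catalysed methanolysis of the primary TBS ether; the hindered six-membered silylene, the lactone and the allylic bromide should survive.

Step 12
Reactants: 15 butenolide primary alcohol
Product: 16 butenolide aldehyde (3R,4S,5R,6R,10R), CH2CHO (C9–C8) on C10
Conditions: Dess–Martin periodinane, CH2Cl2, 25 °C
Reagents that add atoms: none
Why: Dess–Martin oxidation; the non-basic medium should avoid retro-oxa-Michael opening of the β-alkoxy aldehyde and epimerisation at C6.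

Step 13
Reactants: 16 butenolide aldehyde
Product: 18 tricyclic alcohol (3R,4S,5R,6R,7R,8R,10R): α-methylene lactone ring A cis-fused to ring C, free 8-OH, O3/O15 silylene, via allylchromium dichloride 17 (not isolated)
Conditions: CrCl2 (5 equiv), THF, 25 °C, 0.005 M, slow addition of 16; aqueous work-up
Reagents that add atoms: none
Why: Two equivalents of divalent chromium reduce the allylic bromide of 16 to allylchromium 17 (trivalent chromium), which should add through its γ-carbon C7 to the C8 aldehyde in a six-membered chair with chromium bridging O8 and C13, an intramolecular Nozaki–Hiyama–Kishi allylation (SE2′) that moves the double bond to C11=C13. The closest known reaction type is the chromium- or zinc-mediated Barbier cyclisation of 2-(bromomethyl)acrylates and 3-(bromomethyl)butenolides onto aldehydes, used to close medium rings that carry an α-methylene lactone. Ring C (O, C5, C6, C7, C8, C9, C10) is the only ring formed and closes by 7-exo-trig C–C bond formation at the carbonyl. C7 is controlled by the resident C6 centre, because the four-atom tether C5–O–C10–C9 attached at C6 should deliver C8 to the butenolide face that carries C5 (H6/H7 cis); C8 is controlled by the chair, in which the tether is expected to hold C9 pseudo-axial and anti to H7, placing O8 cis to C11. The step needs chemoselectivity for the aldehyde over the lactone (organochromium reagents add only to aldehydes), ring closure over reduction or dimerisation (high dilution, slow addition) and tolerance of strain, since the C6 and C9 arms are trans on ring B; irreversible C–C bond formation pays for the trans-bridged bicycle.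

Step 14
Reactants: 19 (E)-but-2-enal (crotonaldehyde)
Product: 21 (2Z)-2-bromobut-2-enal, via 2,3-dibromobutanal 20 (not isolated)
Conditions: Br2, CH2Cl2, 0 °C; then Et3N, 0 to 25 °C
Reagents that add atoms: bromine, BrBr
Why: bromine addition to the enal and E1cB loss of HBr (acidic C2–H, bromide from C3) should give the more stable Z isomer with bromine cis to the methyl group.

Step 15
Reactants: 21 (2Z)-2-bromobut-2-enal
Product: 22 (2Z)-2-bromobut-2-en-1-ol
Conditions: NaBH4, CeCl3·7H2O, MeOH, 0 °C
Reagents that add atoms: none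
Why: Luche 1,2-reduction of the enal, which should leave the vinyl bromide and its geometry unchanged.

Step 16
Reactants: 22 (2Z)-2-bromobut-2-en-1-ol
Product: 24 (2Z)-2-(hydroxymethyl)but-2-enoic acid, via dilithio species 23 (not isolated)
Conditions: n-BuLi (1 equiv), Et2O, −78 °C; t-BuLi (2 equiv), −78 °C; CO2; aq. HCl
Reagents that add atoms: carbon dioxide, O=C=O
Why: alkoxide formation and bromine–lithium exchange give a configurationally stable vinyllithium that should be carboxylated with retention, so the carboxyl group ends cis to the methyl group (Z).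

Step 17
Reactants: 24 (2Z)-2-(hydroxymethyl)but-2-enoic acid
Product: 26 (2Z)-2-(acetoxymethyl)but-2-enoic acid, via mixed acetic anhydride 25 (not isolated)
Conditions: Ac2O, pyridine, CH2Cl2, 0 °C; then H2O, THF
Reagents that add atoms: acetic anhydride, CC(=O)OC(C)=O
Why: O-acetylation of the primary alcohol; the mixed anhydride formed at the carboxyl group is hydrolysed on aqueous work-up, and the absence of DMAP should avoid Z to E isomerisation.

Step 18
Reactants: 18 tricyclic alcohol; 26 (2Z)-2-(acetoxymethyl)but-2-enoic acid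
Product: 28 C8 ester (3R,4S,5R,6R,7R,8R,10R), O3/O15 silylene retained, via trichlorobenzoic mixed anhydride 27 (not isolated)
Conditions: 26, 2,4,6-trichlorobenzoyl chloride, Et3N, toluene, 25 °C; then 18, toluene, 80 °C
Reagents that add atoms: none
Why: Yamaguchi-type acylation through the mixed anhydride without a nucleophilic amine catalyst, which should keep the Z geometry of the acyl group; O-acylation retains C8.

Step 19
Reactants: 28 C8 ester
Product: 29 3,15-diol (3R,4R,5R,6R,7R,8R,10R)
Conditions: HF·pyridine, pyridine, THF, 0 to 25 °C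
Reagents that add atoms: none
Why: fluoride cleavage of the di-tert-butylsilylene; the esters, the allylic acetate and the α-methylene lactone should be stable to buffered HF·pyridine.

Step 20
Reactants: 29 3,15-diol
Product: 30 target, CNP0426612.2 (3R,4R,5R,6R,7R,8R,10R)
Conditions: AcCl (1.05 equiv), 2,4,6-collidine, CH2Cl2, −78 °C
Reagents that add atoms: acetyl chloride, CC(Cl)=O
Why: selective acetylation; at −78 °C acetyl chloride/collidine should acylate the primary C15 hydroxyl and leave the hindered secondary C3 hydroxyl free.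

**Compound list**

1 | (R)-(−)-linalool, (3R)-3,7-dimethylocta-1,6-dien-3-ol | O[C@](C)(CCC=C(C)C)C=C | starting material
2 | (3R)-3,7-dimethyloct-6-ene-1,3-diol | O[C@](C)(CCC=C(C)C)CCO | intermediate
3 | (3R)-1-[(tert-butyldimethylsilyl)oxy]-3,7-dimethyloct-6-en-3-ol | O[C@](C)(CCC=C(C)C)CCO[Si](C)(C)C(C)(C)C | intermediate
4 | (5R)-5-{2-[(tert-butyldimethylsilyl)oxy]ethyl}-5-methyloxolan-2-ol (both anomers) | OC1CC[C@](C)(CCO[Si](C)(C)C(C)(C)C)O1 | intermediate
5 | 4-vinyl-1,3-dioxolan-2-one (vinyl ethylene carbonate, racemic) | C=CC1COC(=O)O1 | starting material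
6 | (2R,3R,6R)-8-[(tert-butyldimethylsilyl)oxy]-2-ethenyl-6-methyloctane-1,3,6-triol | O[C@](C)(CC[C@@H](O)[C@H](C=C)CO)CCO[Si](C)(C)C(C)(C)C | intermediate
7 | (4R,5R)-2,2-di-tert-butyl-4-{(3R)-5-[(tert-butyldimethylsilyl)oxy]-3-hydroxy-3-methylpentyl}-5-ethenyl-1,3,2-dioxasilinane | O[C@](C)(CC[C@H]1O[Si](C(C)(C)C)(C(C)(C)C)OC[C@H]1C=C)CCO[Si](C)(C)C(C)(C)C | intermediate
8 | ring-B alkylmercury trifluoroacetate (C6–HgOCOCF3; 3R,4S,5R,10R) | FC(F)(F)C(=O)O[Hg]C[C@@H]1O[C@](C)(CC[C@H]2O[Si](C(C)(C)C)(C(C)(C)C)OC[C@@H]12)CCO[Si](C)(C)C(C)(C)C | intermediate (not isolated)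
9 | ring-B alcohol (3R,4S,5R,10R), CH2OH on C5, O3/O15 di-tert-butylsilylene, C8 OTBS | OC[C@@H]1O[C@](C)(CC[C@H]2O[Si](C(C)(C)C)(C(C)(C)C)OC[C@@H]12)CCO[Si](C)(C)C(C)(C)C | intermediate
10 | ring-B aldehyde (3R,4S,5R,10R), CHO on C5 | O=C[C@@H]1O[C@](C)(CC[C@H]2O[Si](C(C)(C)C)(C(C)(C)C)OC[C@@H]12)CCO[Si](C)(C)C(C)(C)C | intermediate
11 | allylic alcohol (3R,4S,5R,6R,10R), CH(OH)CH=CH2 on C5 | C=C[C@@H](O)[C@@H]1O[C@](C)(CC[C@H]2O[Si](C(C)(C)C)(C(C)(C)C)OC[C@@H]12)CCO[Si](C)(C)C(C)(C)C | intermediate
12 | 2-(bromomethyl)acrylic acid, 2-(bromomethyl)prop-2-enoic acid | C=C(CBr)C(=O)O | starting material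
13 | O6 2-(bromomethyl)acrylate of 11 (3R,4S,5R,6R,10R) | C=C[C@@H](OC(=O)C(=C)CBr)[C@@H]1O[C@](C)(CC[C@H]2O[Si](C(C)(C)C)(C(C)(C)C)OC[C@@H]12)CCO[Si](C)(C)C(C)(C)C | intermediate
14 | 3-(bromomethyl)butenolide, C8 OTBS (3R,4S,5R,6R,10R) | BrCC1=C[C@H]([C@@H]2O[C@](C)(CC[C@H]3O[Si](C(C)(C)C)(C(C)(C)C)OC[C@@H]23)CCO[Si](C)(C)C(C)(C)C)OC1=O | intermediate
15 | 3-(bromomethyl)butenolide, C8 OH (3R,4S,5R,6R,10R) | BrCC1=C[C@H]([C@@H]2O[C@](C)(CC[C@H]3O[Si](C(C)(C)C)(C(C)(C)C)OC[C@@H]23)CCO)OC1=O | intermediate
16 | 3-(bromomethyl)butenolide, C8 aldehyde (3R,4S,5R,6R,10R) | BrCC1=C[C@H]([C@@H]2O[C@](C)(CC[C@H]3O[Si](C(C)(C)C)(C(C)(C)C)OC[C@@H]23)CC=O)OC1=O | intermediate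
17 | allylchromium dichloride from 16 (C13–CrCl2, trivalent chromium) | Cl[Cr](Cl)CC1=C[C@H]([C@@H]2O[C@](C)(CC[C@H]3O[Si](C(C)(C)C)(C(C)(C)C)OC[C@@H]23)CC=O)OC1=O | intermediate (not isolated)
18 | tricyclic 8-alcohol, O3/O15 silylene (3R,4S,5R,6R,7R,8R,10R) | C=C1C(=O)O[C@H]2[C@@H]3O[C@](C)(CC[C@H]4O[Si](C(C)(C)C)(C(C)(C)C)OC[C@@H]34)C[C@@H](O)[C@@H]12 | intermediate
19 | (E)-but-2-enal (crotonaldehyde) | C/C=C/C=O | starting material
20 | 2,3-dibromobutanal | CC(Br)C(Br)C=O | intermediate (not isolated)
21 | (2Z)-2-bromobut-2-enal | C/C=C(\Br)C=O | intermediate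
22 | (2Z)-2-bromobut-2-en-1-ol | C/C=C(\Br)CO | intermediate
23 | lithium (2E)-2-lithiobut-2-en-1-olate (lithium cis to the methyl group) | C/C=C(\[Li])CO[Li] | intermediate (not isolated)
24 | (2Z)-2-(hydroxymethyl)but-2-enoic acid | C/C=C(/CO)C(=O)O | intermediate
25 | acetic (2Z)-2-(acetoxymethyl)but-2-enoic anhydride | C/C=C(/COC(C)=O)C(=O)OC(C)=O | intermediate (not isolated)
26 | (2Z)-2-(acetoxymethyl)but-2-enoic acid | C/C=C(/COC(C)=O)C(=O)O | intermediate
27 | (2Z)-2-(acetoxymethyl)but-2-enoic 2,4,6-trichlorobenzoic anhydride | C/C=C(/COC(C)=O)C(=O)OC(=O)c1c(Cl)cc(Cl)cc1Cl | intermediate (not isolated)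
28 | tricyclic C8 ester, O3/O15 silylene (3R,4S,5R,6R,7R,8R,10R) | C=C1C(=O)O[C@H]2[C@@H]3O[C@](C)(CC[C@H]4O[Si](C(C)(C)C)(C(C)(C)C)OC[C@@H]34)C[C@@H](OC(=O)/C(=C\C)COC(C)=O)[C@@H]12 | intermediate
29 | tricyclic C8 ester, 3,15-diol (3R,4R,5R,6R,7R,8R,10R) | C=C1C(=O)O[C@H]2[C@@H]3O[C@](C)(CC[C@@H](O)[C@H]3CO)C[C@@H](OC(=O)/C(=C\C)COC(C)=O)[C@@H]12 | intermediate
30 | CNP0426612.2 (3R,4R,5R,6R,7R,8R,10R) | C=C1C(=O)O[C@H]2[C@@H]3O[C@](C)(CC[C@@H](O)[C@H]3COC(C)=O)C[C@@H](OC(=O)/C(=C\C)COC(C)=O)[C@@H]12 | target

**Count and risks**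

Total step count: 20. Longest linear sequence: 16 steps (steps 1–13 and 18–20); steps 14–17 make the acyl side chain.

Steps most likely to fail:

1. Step 6. The seven-membered closure by the hindered tertiary hydroxyl may be too slow, so that intermolecular capture of the mercurinium ion or acid-induced loss of the silyl groups competes, or the facial selectivity at C5 may be poor. The fallback replaces alkene activation by π-allyl etherification and runs from 7 back to 10. Cross-metathesis of 7 with allyl methyl carbonate (second-generation Grubbs catalyst) should give the (E)-allylic methyl carbonate F1. Pd2(dba)3 (zerovalent palladium) with 1,4-bis(diphenylphosphino)butane ionises F1 to a π-allyl complex on which the tertiary hydroxyl closes at C5, giving the 5-vinyl oxepane F2 with the vinyl group on the convex face. Ozonolysis of F2 (O3, then PPh3) returns aldehyde 10.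

2. Step 13. Poor facial selectivity at the aldehyde carbon, with the C9 arm taking the pseudo-equatorial site of the chair, would deliver the C8 epimer; acyl migration of the lactone to O8 is a lesser hazard. The fallback sets C8 by inversion instead of by the cyclisation and runs from 16 to 28. The same chromium-mediated closure then gives the 8-epi alcohol F3, which is esterified with acid 26 under Mitsunobu conditions (PPh3, diisopropyl azodicarboxylate); this installs the acyl group with inversion at C8 and gives 28 directly, so that step 18 is not needed.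

3. Step 10. Ring closure onto the electron-poor 1,1-disubstituted alkene may be sluggish and the catalyst may decompose before the trisubstituted butenolide forms; the preceding acylation may also suffer from attack of DMAP on the allylic bromide.

**Further compounds**

F1 | step 6 | (E)-allylic methyl carbonate from 7 (C5=C6–CH2OCO2Me) | O[C@](C)(CC[C@H]1O[Si](C(C)(C)C)(C(C)(C)C)OC[C@H]1/C=C/COC(=O)OC)CCO[Si](C)(C)C(C)(C)C
F2 | step 6 | ring-B 5-vinyl oxepane (3R,4S,5S,10R) | C=C[C@@H]1O[C@](C)(CC[C@H]2O[Si](C(C)(C)C)(C(C)(C)C)OC[C@@H]12)CCO[Si](C)(C)C(C)(C)C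
F3 | step 13 | 8-epi tricyclic alcohol (8S) | C=C1C(=O)O[C@H]2[C@@H]3O[C@](C)(CC[C@H]4O[Si](C(C)(C)C)(C(C)(C)C)OC[C@@H]34)C[C@H](O)[C@@H]12
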